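**Plan**

- Retrosynthesis: the O1–C7a enol-ether bond is opened first, giving a cyclic 1,3-dione with a pendant benzylic alcohol. The carbocycle C3a–C4–C5–C6–C7–C7a is then contracted by joining C4 to C7 (a bicyclo[2.2.0]hex-5-en-2-one) and cut at C7–C7a and C3a–C4 into a cyclobutenone (C4, C5, C6, C7) and an ynol ether (C7a≡C3a, carrying C3 and C2).
- Enabling feature: the six-membered ring holds the diene C7=C7a–C3a=C4 between the C6 ketone and the O1 donor on C7a. This is the 4π-opened form of a cyclobutene (C7a=C3a) fused to a cyclobutanone, and its polarity (enolisable C7, oxocarbenium-type C7a) matches a Ficini-type [2+2] of an ynol ether with an enone.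
- Forward: cyclobutenone 7 and silyl ynol ether 16 are made separately (four steps each). Their silver-catalysed union builds the transient cyclobutene, whose central bond opens so that the four-membered ketone becomes the six-membered dienone. The dihydrofuran is closed last.
- Stereochemistry: C5 comes from a Pd/PHOX allylation of a cyclobutanone enol ether (catalyst control) and is never part of a bond change afterwards. C3 comes by chirality transfer from (R)-but-3-yn-2-ol through an allenylzinc reagent. C2 comes from the anti-selective closed transition state of that addition. The target is (2S,3S,5S).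

Key step: step 9

Assumption: (S)-t-BuPHOX is taken to deliver the allyl group to the same enolate face as in the 2-alkylcycloalkanone series, which corresponds to (R)-5; if the sense proves opposite, (R)-t-BuPHOX is used.

**Step 1**
Reactants: 1 1,2-bis(trimethylsilyloxy)cyclobut-1-ene
Product: 3 2-methoxycyclobutan-1-one (racemic), via 2-hydroxycyclobutan-1-one 2 (not isolated)
Conditions: MeOH, 65 °C; then TsOH·H2O (10 mol %), 50 °C; aq. HCl work-up
Reagents that add atoms: methanol, CO
Why: Methanolysis of the bis-silyl enediol ether gives the acyloin 2, and acid-catalysed exchange of its hydroxyl for methoxy through the hemiketal/enediol monoether (α-ketol-type carbonyl transposition, known for 2-hydroxycyclobutanone with alcohols) gives 3, whose stereocentre is irrelevant because it is planarised in step 2.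

**Step 2**
Reactants: 3 2-methoxycyclobutan-1-one
Product: 4 1-methoxy-2-(trimethylsilyloxy)cyclobut-1-ene
Conditions: Me3SiCl, NaI, Et3N, MeCN, 0 → 23 °C
Reagents that add atoms: chlorotrimethylsilane, C[Si](C)(C)Cl
Why: Silyl enol ether formation under equilibrating conditions (Me3SiI formed in situ, Et3N) should favour the more substituted enol ether on the side of the more acidic C–H flanked by C=O and OMe, giving the tetrasubstituted 1,2-dioxygenated cyclobutene.

**Step 3**
Reactants: 4 1-methoxy-2-(trimethylsilyloxy)cyclobut-1-ene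
Product: 5 (R)-2-allyl-2-methoxycyclobutan-1-one
Conditions: Pd2(dba)3 (2.5 mol %), (S)-t-BuPHOX (6.25 mol %), diallyl carbonate (1.05 equiv), Bu4N[Ph3SiF2] (35 mol %), THF, 25 °C
Reagents that add atoms: diallyl carbonate, C=CCOC(=O)OCC=C
Why: Enantioselective Tsuji allylation of a silyl enol ether (asymmetric allylic alkylation with zerovalent palladium): fluoride-triggered desilylation releases the tetrasubstituted α-methoxy enolate, which is allylated on one face within the chiral (PHOX)Pd(allyl) complex, so the ligand sets the quaternary centre (the later C5).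

**Step 4**
Reactants: 5 (R)-2-allyl-2-methoxycyclobutan-1-one
Product: 7 (S)-4-allyl-4-methoxycyclobut-2-en-1-one, via α-phenylselanyl ketone 6 (not isolated)
Conditions: LiN(i-Pr)2, THF, −78 °C; PhSeBr, −78 °C; then 30% H2O2 aq., 0 → 20 °C; product kept cold in solution and used at once
Reagents that add atoms: none
Why: Selenoxide elimination: only C4 carries α-hydrogens, so enolisation and selenenylation are regiospecific, and syn-elimination of the selenoxide below room temperature should introduce the C2=C3 double bond without touching the quaternary centre or heating the 4-alkoxycyclobutenone to the point of electrocyclic opening.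

**Step 5**
Reactants: 8 (R)-but-3-yn-2-ol
Product: 9 (R)-but-3-yn-2-yl methanesulfonate
Conditions: MsCl, Et3N, CH2Cl2, −78 → 0 °C
Reagents that add atoms: methanesulfonyl chloride, CS(=O)(=O)Cl
Why: O-Sulfonylation of the alcohol, in which the C–O bond is not broken, so the configuration is retained.

**Step 6**
Reactants: 9 (R)-but-3-yn-2-yl methanesulfonate; 10 3,4,5-trimethoxybenzaldehyde
Product: 12 (1S,2S)-2-methyl-1-(3,4,5-trimethoxyphenyl)but-3-yn-1-ol, via allenylzinc reagent 11 (not isolated)
Conditions: Pd(OAc)2 (5 mol %), PPh3 (5 mol %), Et2Zn (3 equiv), THF, −78 → −20 °C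
Reagents that add atoms: none
Why: Marshall propargylation: zerovalent palladium displaces the mesylate anti (SN2'), transmetalation with Et2Zn gives the configurationally defined allenylzinc 11, and its addition to the aldehyde through a closed six-membered SE2' transition state should transfer the axial chirality to C3 and place the aryl group anti to the methyl group (anti adduct, sets C2), the minor syn isomer being removed by chromatography.

**Step 7**
Reactants: 12 (1S,2S)-2-methyl-1-(3,4,5-trimethoxyphenyl)but-3-yn-1-ol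
Product: 13 tert-butyldimethyl{[(1S,2S)-2-methyl-1-(3,4,5-trimethoxyphenyl)but-3-yn-1-yl]oxy}silane
Conditions: TBSOTf, 2,6-lutidine, CH2Cl2, −78 → 0 °C
Reagents that add atoms: tert-butyldimethylsilyl trifluoromethanesulfonate, CC(C)(C)[Si](C)(C)OS(=O)(=O)C(F)(F)F
Why: Silyl ether formation masks the alcohol against the organolithium and peroxide of step 8 and against addition to the activated ynol ether in step 9, and no stereocentre is touched.

**Step 8**
Reactants: 13 tert-butyldimethyl{[(1S,2S)-2-methyl-1-(3,4,5-trimethoxyphenyl)but-3-yn-1-yl]oxy}silane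
Product: 16 tert-butyldimethyl{[(1S,2S)-2-methyl-4-[(triisopropylsilyl)oxy]-1-(3,4,5-trimethoxyphenyl)but-3-yn-1-yl]oxy}silane, via lithium acetylide 14 (not isolated), via lithium ynolate 15 (not isolated)
Conditions: n-BuLi, THF, −78 °C; LiOOt-Bu (from t-BuOOH and LiN(SiMe3)2), −78 → 0 °C; TIPSOTf, −78 → 0 °C
Reagents that add atoms: tert-butyl hydroperoxide, CC(C)(C)OO; triisopropylsilyl trifluoromethanesulfonate, CC(C)[Si](C(C)C)(C(C)C)OS(=O)(=O)C(F)(F)F
Why: Oxidation of the lithium acetylide with lithium tert-butylperoxide gives the lithium ynolate, which the bulky silyl triflate silylates on oxygen to an isolable silyl ynol ether (known siloxy alkyne synthesis), the stereocentres not being involved.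

**Step 9**
Reactants: 7 (S)-4-allyl-4-methoxycyclobut-2-en-1-one; 16 tert-butyldimethyl{[(1S,2S)-2-methyl-4-[(triisopropylsilyl)oxy]-1-(3,4,5-trimethoxyphenyl)but-3-yn-1-yl]oxy}silane
Product: 18 (S)-6-allyl-4-[(1S,2S)-1-[(tert-butyldimethylsilyl)oxy]-1-(3,4,5-trimethoxyphenyl)propan-2-yl]-6-methoxy-3-[(triisopropylsilyl)oxy]cyclohexa-2,4-dien-1-one, via bicyclo[2.2.0]hexenone 17 (not isolated)
Conditions: AgNTf2 (10 mol %), 4 Å MS, CH2Cl2, −40 → 23 °C
Reagents that add atoms: none
Why: Proposed new method: silver-promoted conjugate addition of the nucleophilic β-carbon of ynol ether 16 to C3 of the strained enone 7 gives an enolate/silyl ketenium zwitterion that collapses by 4-exo-dig attack of the enolate α-carbon on the ketenium carbon to the bicyclo[2.2.0]hex-5-en-2-one 17 (closest known reaction: the silver-catalysed, Ficini-type [2+2] cycloaddition of siloxy alkynes with cyclic enones). The central bond of 17 joins the enolisable ketone α-carbon to a carbon allylic to the siloxy-substituted double bond, so its strain-driven, push–pull-assisted cleavage (the cyclobutene ring opening known for bicyclo[2.2.0]hex-2-enes) should enlarge the four-membered ketone by the two alkyne carbons to the cyclohexa-2,4-dienone 18. The six-membered ring is therefore not closed directly but arises by ring enlargement, the only ring closure being that of the transient cyclobutene. No permanent stereocentre is formed (the two bridgehead centres of 17 are erased on opening), and the quaternary centre is never part of a breaking or forming bond, so its configuration from step 3 is retained. The step needs head-to-head regiochemistry (oxygen-bearing alkyne carbon to the enone α-carbon), secured by the matched polarity of ynol ether and enone, and 1,4-addition in preference to 1,2-addition or to thermal opening of 7 to its achiral vinylketene, secured by the soft silver catalyst and temperatures at or below 23 °C.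

**Step 10**
Reactants: 18 (S)-6-allyl-4-[(1S,2S)-1-[(tert-butyldimethylsilyl)oxy]-1-(3,4,5-trimethoxyphenyl)propan-2-yl]-6-methoxy-3-[(triisopropylsilyl)oxy]cyclohexa-2,4-dien-1-one
Product: 20 (2S,3S,5S)-5-allyl-5-methoxy-3-methyl-2-(3,4,5-trimethoxyphenyl)-2,3-dihydro-1-benzofuran-6(5H)-one, via hydroxy dione 19 (not isolated)
Conditions: HF·pyridine, THF/pyridine, 0 → 23 °C; then CSA (10 mol %), 4 Å MS, CH2Cl2, 23 °C
Reagents that add atoms: none
Why: Desilylation frees the cyclic 1,3-dione and the benzylic alcohol, and acid-catalysed vinylogous ester formation (5-exo-trig hemiketalisation at C7a, then dehydration) should close the dihydrofuran on the only carbonyl within reach, C2 keeping its configuration because its C–O bond is not broken and any ionisation of the benzylic position re-closing to the same, more stable 2,3-trans ring.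

**Compound list**

1 | 1,2-bis(trimethylsilyloxy)cyclobut-1-ene | C[Si](C)(C)OC1=C(O[Si](C)(C)C)CC1 | starting material
2 | 2-hydroxycyclobutan-1-one (racemic) | O=C1CCC1O | intermediate
3 | 2-methoxycyclobutan-1-one (racemic) | COC1CCC1=O | intermediate
4 | 1-methoxy-2-(trimethylsilyloxy)cyclobut-1-ene | COC1=C(O[Si](C)(C)C)CC1 | intermediate
5 | (R)-2-allyl-2-methoxycyclobutan-1-one | C=CC[C@]1(OC)CCC1=O | intermediate
6 | (2S)-2-allyl-2-methoxy-4-(phenylselanyl)cyclobutan-1-one (both C4 epimers) | C=CC[C@]1(OC)CC([Se]c2ccccc2)C1=O | intermediate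
7 | (S)-4-allyl-4-methoxycyclobut-2-en-1-one | C=CC[C@]1(OC)C=CC1=O | intermediate
8 | (R)-but-3-yn-2-ol | C#C[C@@H](C)O | starting material
9 | (R)-but-3-yn-2-yl methanesulfonate | C#C[C@@H](C)OS(C)(=O)=O | intermediate
10 | 3,4,5-trimethoxybenzaldehyde | COc1cc(C=O)cc(OC)c1OC | starting material
11 | (aS)-buta-1,2-dien-1-yl(ethyl)zinc (axial configuration given in the name only) | CC=C=C[Zn]CC | intermediate
12 | (1S,2S)-2-methyl-1-(3,4,5-trimethoxyphenyl)but-3-yn-1-ol | C#C[C@H](C)[C@H](O)c1cc(OC)c(OC)c(OC)c1 | intermediate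
13 | tert-butyldimethyl{[(1S,2S)-2-methyl-1-(3,4,5-trimethoxyphenyl)but-3-yn-1-yl]oxy}silane | C#C[C@H](C)[C@H](O[Si](C)(C)C(C)(C)C)c1cc(OC)c(OC)c(OC)c1 | intermediate
14 | lithium (3S,4S)-4-[(tert-butyldimethylsilyl)oxy]-3-methyl-4-(3,4,5-trimethoxyphenyl)but-1-yn-1-ide | [Li]C#C[C@H](C)[C@H](O[Si](C)(C)C(C)(C)C)c1cc(OC)c(OC)c(OC)c1 | intermediate
15 | lithium (3S,4S)-4-[(tert-butyldimethylsilyl)oxy]-3-methyl-4-(3,4,5-trimethoxyphenyl)but-1-yn-1-olate | [Li]OC#C[C@H](C)[C@H](O[Si](C)(C)C(C)(C)C)c1cc(OC)c(OC)c(OC)c1 | intermediate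
16 | tert-butyldimethyl{[(1S,2S)-2-methyl-4-[(triisopropylsilyl)oxy]-1-(3,4,5-trimethoxyphenyl)but-3-yn-1-yl]oxy}silane | CC(C)[Si](OC#C[C@H](C)[C@H](O[Si](C)(C)C(C)(C)C)c1cc(OC)c(OC)c(OC)c1)(C(C)C)C(C)C | intermediate
17 | (3S)-3-allyl-5-[(1S,2S)-1-[(tert-butyldimethylsilyl)oxy]-1-(3,4,5-trimethoxyphenyl)propan-2-yl]-3-methoxy-6-[(triisopropylsilyl)oxy]bicyclo[2.2.0]hex-5-en-2-one (cis-fused, either bridgehead face) | C=CC[C@]1(OC)C2C(C1=O)C(O[Si](C(C)C)(C(C)C)C(C)C)=C2[C@H](C)[C@H](O[Si](C)(C)C(C)(C)C)c1cc(OC)c(OC)c(OC)c1 | intermediate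
18 | (S)-6-allyl-4-[(1S,2S)-1-[(tert-butyldimethylsilyl)oxy]-1-(3,4,5-trimethoxyphenyl)propan-2-yl]-6-methoxy-3-[(triisopropylsilyl)oxy]cyclohexa-2,4-dien-1-one | C=CC[C@]1(OC)C=C([C@H](C)[C@H](O[Si](C)(C)C(C)(C)C)c2cc(OC)c(OC)c(OC)c2)C(O[Si](C(C)C)(C(C)C)C(C)C)=CC1=O | intermediate
19 | (S)-6-allyl-4-[(1S,2S)-1-hydroxy-1-(3,4,5-trimethoxyphenyl)propan-2-yl]-6-methoxycyclohex-4-ene-1,3-dione | C=CC[C@]1(OC)C=C([C@H](C)[C@H](O)c2cc(OC)c(OC)c(OC)c2)C(=O)CC1=O | intermediate
20 | (2S,3S,5S)-5-allyl-5-methoxy-3-methyl-2-(3,4,5-trimethoxyphenyl)-2,3-dihydro-1-benzofuran-6(5H)-one | C=CC[C@]1(OC)C=C2C(=CC1=O)O[C@H](c1cc(OC)c(OC)c(OC)c1)[C@H]2C | target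

**Step count and risks**

Total step count: 10. Longest linear sequence: 6 steps (8 → 20 through steps 5–10; equally 1 → 20 through steps 1–4, 9 and 10).

Steps most likely to fail:

1. Step 9. The ynol ether may add 1,2 to the strained carbonyl, the cyclobutenone may oligomerise, or 7 may open thermally to its vinylketene with loss of configuration at the quaternary centre. The fallback uses known enolate chemistry, sets out from 13 and 7 and returns at 19. Compound 13 is taken through the first two stages of step 8, and the ynolate 15 is quenched with HCl/MeOH instead of the silyl triflate (ynolate to ketene to ester, as in the last stage of a Kowalski homologation) to give methyl (3S,4S)-4-[(tert-butyldimethylsilyl)oxy]-3-methyl-4-(3,4,5-trimethoxyphenyl)butanoate F1. LiN(i-Pr)2 and Me3SiCl convert it into the silyl ketene acetal [(3S,4S)-4-[(tert-butyldimethylsilyl)oxy]-1-methoxy-3-methyl-4-(3,4,5-trimethoxyphenyl)but-1-en-1-yl]oxytrimethylsilane F2. Its Mukaiyama–Michael addition to 7 (Me3SiOTf cat., CH2Cl2, −78 °C, aqueous work-up) should give methyl (3S,4S)-2-[(2S)-2-allyl-2-methoxy-3-oxocyclobutyl]-4-[(tert-butyldimethylsilyl)oxy]-3-methyl-4-(3,4,5-trimethoxyphenyl)butanoate F3, a mixture at the two new centres, both of which are erased later. NaOMe in MeOH should then bring about E1cB retro-Michael cleavage of the strained ring bond between the ketone α-carbon and the ester β-carbon, followed by Claisen cyclisation of the liberated methyl ketone enolate onto the ester. This gives (S)-6-allyl-4-[(1S,2S)-1-[(tert-butyldimethylsilyl)oxy]-1-(3,4,5-trimethoxyphenyl)propan-2-yl]-6-methoxycyclohex-4-ene-1,3-dione F4. HF·pyridine removes the silyl group to give 19, which is cyclised as in the second half of step 10.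

2. Step 3. Enantiofacial discrimination on the small, α-alkoxy-substituted enolate may be insufficient. The fallback sets out from 4 and returns at 18, and lets the enantiopure partner sort the two series. Allylation of 4 without a chiral ligand (Pd(PPh3)4, diallyl carbonate, Bu4N[Ph3SiF2]) gives racemic 2-allyl-2-methoxycyclobutan-1-one F5. Step 4 converts it through racemic 2-allyl-2-methoxy-4-(phenylselanyl)cyclobutan-1-one F6 into racemic 4-allyl-4-methoxycyclobut-2-en-1-one F7. In step 9 the single-enantiomer ynol ether 16 turns the two enantiomers of F7 into 18 and, through the (3R)-epimer of 17 F8, into the (6R)-epimer of 18 F9. These are diastereomers and are separated by chromatography, after which 18 continues as written.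

3. Step 4. The strained enone may be lost during the oxidative elimination, by conjugate addition of selenium by-products or peroxide, or by ring opening. The fallback sets out from 5 and returns at 7. The enolate of 5 is trapped as the silyl enol ether (S)-[(4-allyl-4-methoxycyclobut-1-en-1-yl)oxy]trimethylsilane F10 (LiN(i-Pr)2, Me3SiCl, THF, −78 °C), which is dehydrogenated under Saegusa–Ito conditions (Pd(OAc)2, MeCN, 23 °C) to 7.

Further compounds
F1 | step 9 | methyl (3S,4S)-4-[(tert-butyldimethylsilyl)oxy]-3-methyl-4-(3,4,5-trimethoxyphenyl)butanoate | COC(=O)C[C@H](C)[C@H](O[Si](C)(C)C(C)(C)C)c1cc(OC)c(OC)c(OC)c1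
F2 | step 9 | [(3S,4S)-4-[(tert-butyldimethylsilyl)oxy]-1-methoxy-3-methyl-4-(3,4,5-trimethoxyphenyl)but-1-en-1-yl]oxytrimethylsilane | COC(O[Si](C)(C)C)=C[C@H](C)[C@H](O[Si](C)(C)C(C)(C)C)c1cc(OC)c(OC)c(OC)c1
F3 | step 9 | methyl (3S,4S)-2-[(2S)-2-allyl-2-methoxy-3-oxocyclobutyl]-4-[(tert-butyldimethylsilyl)oxy]-3-methyl-4-(3,4,5-trimethoxyphenyl)butanoate | COC(=O)C(C1CC(=O)[C@]1(OC)CC=C)[C@H](C)[C@H](O[Si](C)(C)C(C)(C)C)c1cc(OC)c(OC)c(OC)c1
F4 | step 9 | (S)-6-allyl-4-[(1S,2S)-1-[(tert-butyldimethylsilyl)oxy]-1-(3,4,5-trimethoxyphenyl)propan-2-yl]-6-methoxycyclohex-4-ene-1,3-dione | C=CC[C@]1(OC)C=C([C@H](C)[C@H](O[Si](C)(C)C(C)(C)C)c2cc(OC)c(OC)c(OC)c2)C(=O)CC1=O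
F5 | step 3 | racemic 2-allyl-2-methoxycyclobutan-1-one | C=CCC1(OC)CCC1=O
F6 | step 3 | racemic 2-allyl-2-methoxy-4-(phenylselanyl)cyclobutan-1-one | C=CCC1(OC)CC([Se]c2ccccc2)C1=O
F7 | step 3 | racemic 4-allyl-4-methoxycyclobut-2-en-1-one | C=CCC1(OC)C=CC1=O
F8 | step 3 | (3R)-3-allyl-5-[(1S,2S)-1-[(tert-butyldimethylsilyl)oxy]-1-(3,4,5-trimethoxyphenyl)propan-2-yl]-3-methoxy-6-[(triisopropylsilyl)oxy]bicyclo[2.2.0]hex-5-en-2-one | C=CC[C@@]1(OC)C2C(C1=O)C(O[Si](C(C)C)(C(C)C)C(C)C)=C2[C@H](C)[C@H](O[Si](C)(C)C(C)(C)C)c1cc(OC)c(OC)c(OC)c1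
F9 | step 3 | (R)-6-allyl-4-[(1S,2S)-1-[(tert-butyldimethylsilyl)oxy]-1-(3,4,5-trimethoxyphenyl)propan-2-yl]-6-methoxy-3-[(triisopropylsilyl)oxy]cyclohexa-2,4-dien-1-one | C=CC[C@@]1(OC)C=C([C@H](C)[C@H](O[Si](C)(C)C(C)(C)C)c2cc(OC)c(OC)c(OC)c2)C(O[Si](C(C)C)(C(C)C)C(C)C)=CC1=O
F10 | step 4 | (S)-[(4-allyl-4-methoxycyclobut-1-en-1-yl)oxy]trimethylsilane | C=CC[C@]1(OC)CC=C1O[Si](C)(C)C
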